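**Strategy.** The 4-methyl-1-isopropylcyclohex-3-enyl (terpinen-4-yl) ring is cut across two opposite edges into two three-carbon halves: the C4–C5 bond at the fully substituted carbinol carbon C4, and the C1=C2 ring alkene (p-menthane numbering). C4 is the only stereocentre. In one flask, titanium-catalysed enantioselective addition of a 3-methylbut-3-enylzinc reagent to allyl isopropyl ketone forms C4–C5 and sets C4, and ring-closing metathesis of the resulting acyclic 1,7-diene forms C1=C2: a formal [3+3] annulation of two fragments of similar size. The alcohol is acylated with a dibromo(silyloxy)benzoyl chloride, and twofold Stille prenylation with desilylation finishes the ester.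

Key step: step 3

Remark on the chemistry: the sense of induction of the bis(sulfonamide) ligand on this dialkyl ketone cannot be predicted with certainty, so the ligand antipode that leads to the (R)-alcohol is the one assumed in step 3.

**Step 1**
Reactants: 1 N-methoxy-N,2-dimethylpropanamide (Weinreb amide of isobutyric acid); 2 allylmagnesium bromide
Product: 3 2-methylhex-5-en-3-one (allyl isopropyl ketone)
Conditions: THF, −78 → 0 °C; cold 1 M HCl quench
Reagents that add atoms: none
Why: Weinreb ketone synthesis, in which the chelated tetrahedral adduct should stop at mono-addition and a cold quench should release the β,γ-unsaturated ketone before the alkene can move into conjugation.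

**Step 2**
Reactants: 4 4-bromo-2-methylbut-1-ene
Product: 7 (3-methylbut-3-en-1-yl)[(trimethylsilyl)methyl]zinc, via Grignard reagent 5 (not isolated), via alkylzinc chloride 6 (not isolated)
Conditions: Mg, Et2O, reflux; ZnCl2 (1.0 equiv), Et2O, 0 °C; Me3SiCH2MgCl (1.0 equiv), 0 °C → rt; 1,4-dioxane, filtration under argon; Et2O removed under reduced pressure at 0 °C, toluene
Reagents that add atoms: zinc dichloride (ZnCl2), Cl[Zn]Cl; (trimethylsilyl)methylmagnesium chloride, C[Si](C)(C)C[Mg]Cl
Why: Grignard formation and two successive transmetalations to zinc should give a mixed dialkylzinc in which the trimethylsilylmethyl group is a non-transferable ligand, so that each molecule of bromide 4 supplies one transferable 3-methylbut-3-enyl group; dioxane precipitates the magnesium halides and should leave the salt-free reagent that ligand-controlled carbonyl addition requires.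

**Step 3**
Reactants: 3 2-methylhex-5-en-3-one; 7 (3-methylbut-3-en-1-yl)[(trimethylsilyl)methyl]zinc (2.0 equiv)
Product: 9 (R)-terpinen-4-ol [(1R)-4-methyl-1-(propan-2-yl)cyclohex-3-en-1-ol], via diene alcohol 8 (not isolated)
Conditions: Ti(OiPr)4 (1.2 equiv), trans-cyclohexane-1,2-diamine bis(hydroxycamphorsulfonamide) ligand (HOCSAC, 10 mol %), toluene/hexane, rt; i-PrOH quench, dilute with toluene, argon sparge (removes Me4Si and 2-methylbut-1-ene); second-generation Hoveyda–Grubbs catalyst (5 mol %), 45 °C, argon sparge; aq. NaHCO3, filtration through Celite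
Reagents that add atoms: none
Why: The chiral bis(sulfonamide)–titanium alkoxide complex binds the ketone and delivers the 3-methylbut-3-enyl group, passed from zinc to titanium, to a single carbonyl face, forming C4–C5; the closest known reaction type is the titanium-catalysed enantioselective addition of dialkylzincs to ketones, and the trimethylsilylmethyl group on zinc is a known non-transferable ligand in titanium-mediated organozinc additions. After the remaining zinc reagent is destroyed with propan-2-ol, the ruthenium alkylidene loads on the allyl terminus and closes the ring onto the 1,1-disubstituted alkene by [2+2] cycloaddition and cycloreversion, which is the known ring-closing metathesis to trisubstituted cyclohexenes, and Ti(OiPr)4 is a tolerated additive in such metatheses. The six-membered ring closes by ring-closing olefin metathesis of the 1,7-diene with loss of ethene, forming C1=C2, and the doubly substituted carbinol carbon should favour the folded conformer. The C4 stereocentre is set in the addition under ligand (reagent) control, which has to distinguish the α-branched isopropyl arm from the unbranched allyl arm, and the metathesis does not touch it. The step needs 1,2-addition without enolisation or conjugation of the β,γ-unsaturated ketone, which the weakly basic zinc/titanium reagent should secure, and ring closure in preference to oligomerisation, which dilution and the six-membered ring should secure.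

**Step 4**
Reactants: 10 3,5-dibromo-4-hydroxybenzoic acid
Product: 12 3,5-dibromo-4-[(tert-butyldimethylsilyl)oxy]benzoyl chloride, via bis-silyl compound 11 (not isolated)
Conditions: TBSCl (2.2 equiv), imidazole, CH2Cl2, rt; filtration; (COCl)2, DMF (cat.), CH2Cl2, 0 °C → rt; evaporation
Reagents that add atoms: tert-butyldimethylsilyl chloride, CC(C)(C)[Si](C)(C)Cl; oxalyl chloride, O=C(Cl)C(=O)Cl
Why: Silylation of both acidic OH groups followed by the neutral conversion of the silyl ester into the acid chloride (Vilsmeier-type activation by oxalyl chloride/DMF) should leave the aryl silyl ether in place and generate no HCl.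

**Step 5**
Reactants: 9 (R)-terpinen-4-ol; 12 3,5-dibromo-4-[(tert-butyldimethylsilyl)oxy]benzoyl chloride
Product: 14 (1R)-4-methyl-1-(propan-2-yl)cyclohex-3-en-1-yl 3,5-dibromo-4-[(tert-butyldimethylsilyl)oxy]benzoate, via lithium alkoxide 13 (not isolated)
Conditions: n-BuLi (1.05 equiv), THF, −78 → 0 °C; then 12, −78 °C → rt
Reagents that add atoms: none
Why: Nucleophilic acyl substitution of an aroyl chloride by a lithium tertiary alkoxide is the standard way to acylate a hindered tertiary alcohol, and it does not involve the C–O bond of the stereocentre.

**Step 6**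
Reactants: 14 (1R)-4-methyl-1-(propan-2-yl)cyclohex-3-en-1-yl 3,5-dibromo-4-[(tert-butyldimethylsilyl)oxy]benzoate; 15 tributyl(3-methylbut-2-en-1-yl)stannane (2.4 equiv)
Product: 17 (1R)-4-methyl-1-(propan-2-yl)cyclohex-3-en-1-yl 4-hydroxy-3,5-bis(3-methylbut-2-en-1-yl)benzoate (target), via silyl ether 16 (not isolated)
Conditions: Pd(PPh3)4 (10 mol %), DMF, 100 °C; then Bu4NF (excess), AcOH, THF, 0 °C → rt
Reagents that add atoms: none
Why: Twofold Stille cross-coupling (oxidative addition, transmetalation, reductive elimination) should install both linear prenyl groups under neutral conditions that spare the tertiary ester, and buffered fluoride should then cleave the aryl silyl ether and convert the tin halide into insoluble Bu3SnF.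

**Compound list**
1 | N-methoxy-N,2-dimethylpropanamide | CC(C)C(=O)N(C)OC | starting material
2 | allylmagnesium bromide | C=CC[Mg]Br | starting material
3 | 2-methylhex-5-en-3-one | CC(C)C(=O)CC=C | intermediate
4 | 4-bromo-2-methylbut-1-ene | C=C(C)CCBr | starting material
5 | (3-methylbut-3-en-1-yl)magnesium bromide | C=C(C)CC[Mg]Br | intermediate
6 | chloro(3-methylbut-3-en-1-yl)zinc | C=C(C)CC[Zn]Cl | intermediate
7 | (3-methylbut-3-en-1-yl)[(trimethylsilyl)methyl]zinc | C=C(C)CC[Zn]C[Si](C)(C)C | intermediate
8 | (4R)-7-methyl-4-(propan-2-yl)octa-1,7-dien-4-ol | O[C@@](CCC(C)=C)(C(C)C)CC=C | intermediate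
9 | (1R)-4-methyl-1-(propan-2-yl)cyclohex-3-en-1-ol, (R)-terpinen-4-ol | O[C@@]1(C(C)C)CC=C(C)CC1 | intermediate
10 | 3,5-dibromo-4-hydroxybenzoic acid | OC(=O)c1cc(Br)c(O)c(Br)c1 | starting material
11 | tert-butyldimethylsilyl 3,5-dibromo-4-[(tert-butyldimethylsilyl)oxy]benzoate | CC(C)(C)[Si](C)(C)OC(=O)c1cc(Br)c(O[Si](C)(C)C(C)(C)C)c(Br)c1 | intermediate
12 | 3,5-dibromo-4-[(tert-butyldimethylsilyl)oxy]benzoyl chloride | ClC(=O)c1cc(Br)c(O[Si](C)(C)C(C)(C)C)c(Br)c1 | intermediate
13 | lithium (1R)-4-methyl-1-(propan-2-yl)cyclohex-3-en-1-olate | [Li+].[O-][C@@]1(C(C)C)CC=C(C)CC1 | intermediate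
14 | (1R)-4-methyl-1-(propan-2-yl)cyclohex-3-en-1-yl 3,5-dibromo-4-[(tert-butyldimethylsilyl)oxy]benzoate | Brc1cc(C(=O)O[C@@]2(C(C)C)CC=C(C)CC2)cc(Br)c1O[Si](C)(C)C(C)(C)C | intermediate
15 | tributyl(3-methylbut-2-en-1-yl)stannane | CCCC[Sn](CCCC)(CCCC)CC=C(C)C | starting material
16 | (1R)-4-methyl-1-(propan-2-yl)cyclohex-3-en-1-yl 4-[(tert-butyldimethylsilyl)oxy]-3,5-bis(3-methylbut-2-en-1-yl)benzoate | CC(C)=CCc1cc(C(=O)O[C@@]2(C(C)C)CC=C(C)CC2)cc(CC=C(C)C)c1O[Si](C)(C)C(C)(C)C | intermediate
17 | (1R)-4-methyl-1-(propan-2-yl)cyclohex-3-en-1-yl 4-hydroxy-3,5-bis(3-methylbut-2-en-1-yl)benzoate | CC(C)=CCc1cc(C(=O)O[C@@]2(C(C)C)CC=C(C)CC2)cc(CC=C(C)C)c1O | target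

**Step count and risks**
Total: 6 steps. Longest linear sequence: 4 steps (1 or 2, then 3, 5, 6).

Most likely to fail:

1. Step 3. The addition may show poor facial selectivity, may stall at the hindered dialkyl ketone, which has only an isopropyl/allyl difference to read, or may transfer the silylmethyl group in competition. Fallback: from Grignard reagent 5, addition to 4,4,5,5-tetramethyl-2-(3-methylbut-1-en-2-yl)-1,3,2-dioxaborolane should give the vinylboron ate complex F1. Pd(OAc)2/MandyPhos-catalysed conjunctive cross-coupling of F1 with vinyl bromide (NaOTf additive) proceeds by palladium-induced 1,2-migration of the 3-methylbut-3-enyl group from boron to carbon and should give the tertiary boronic ester F2 with catalyst-controlled configuration. NaOH/H2O2 oxidation with retention returns to 8, which is then isolated and closed to 9 by the metathesis stage of step 3.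

2. Step 6. The prenyl group may transfer with allylic transposition, giving 1,1-dimethylallyl isomers, or the second coupling next to the silyloxy group may stay incomplete. Fallback: from 14, Stille coupling with allyltributylstannane, whose allyl group has no regiochemical ambiguity, should give the diallyl ester F3. Cross-metathesis of F3 with excess 2-methylbut-2-ene (second-generation Grubbs catalyst) should convert both allyl groups into prenyl groups and return to 16, which is desilylated as in step 6.

3. Step 1. The double bond may migrate into conjugation with the ketone, or a second equivalent of the allyl reagent may add on premature collapse of the adduct. Fallback: from 2, addition to 2-methylpropanal should give the homoallylic alcohol F4, and oxidation with Dess–Martin periodinane (NaHCO3 buffer) returns to 3.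

**Further compounds**
F1 | step 3 | bromomagnesium 4,4,5,5-tetramethyl-2-(3-methylbut-1-en-2-yl)-2-(3-methylbut-3-en-1-yl)-1,3,2-dioxaborolan-2-uide | C=C(C(C)C)[B-]1(CCC(C)=C)OC(C)(C)C(C)(C)O1.[Mg+]Br
F2 | step 3 | 2-[(4S)-7-methyl-4-(propan-2-yl)octa-1,7-dien-4-yl]-4,4,5,5-tetramethyl-1,3,2-dioxaborolane | CC1(C)OB(OC1(C)C)[C@@](CCC(C)=C)(C(C)C)CC=C
F3 | step 6 | (1R)-4-methyl-1-(propan-2-yl)cyclohex-3-en-1-yl 4-[(tert-butyldimethylsilyl)oxy]-3,5-di(prop-2-en-1-yl)benzoate | C=CCc1cc(C(=O)O[C@@]2(C(C)C)CC=C(C)CC2)cc(CC=C)c1O[Si](C)(C)C(C)(C)C
F4 | step 1 | 2-methylhex-5-en-3-ol (racemic) | CC(C)C(O)CC=C
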